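The synthesis rests on cutting the bond between C1' of ring B and C2 of ring C in the 5,7-dihydroxyflavone unit (unit 2). The key step exploits the C2–H of a plain 5,7-dialkoxychromone. This hydrogen sits on the carbon bound to O1, vinylogous to C4=O, and is the most acidic C–H of ring C. A magnesium-free zinc amide metalates it in the flask, and the chromen-2-ylzinc chloride is joined by Negishi coupling to a crowded aryl bromide. One operation thus functionalizes a C–H bond, completes flavone unit 2 and unites both halves. The precursor is 8-(2-bromo-5-methoxyphenyl)apigenin trimethyl ether (unit 1 plus ring B), with its bromine para to the ring B methoxy group.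

Key step: step 4

Locants: unit 1 is the chromenone that carries the 4-methoxyphenyl group and is linked through its C8. Unit 2 is the 5,7-dioxygenated chromenone (rings A and C) with its aryl ring B, where C1' is bound to C2 of unit 2, C2' is bound to C8 of unit 1, and C4' carries OMe.

Assumption: the target is drawn without a descriptor for the hindered C8–C2' biaryl axis, so no step controls this axis and the material is made in racemic (or equilibrating) form.

Step 1
Reactants: 1 5,7-dimethoxy-2-(4-methoxyphenyl)chromen-4-one (apigenin trimethyl ether)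
Product: 2 8-iodo-5,7-dimethoxy-2-(4-methoxyphenyl)chromen-4-one
Conditions: NIS (1.05 equiv), TFA (cat), MeCN/CH2Cl2, 0 °C to rt
Reagents that add atoms: N-iodosuccinimide, O=C1CCC(=O)N1I
Why: Electrophilic aromatic iodination (SEAr), in which the methylated 5-oxygen makes C8 of ring A (para to 5-OMe, ortho to 7-OMe and O1) the most nucleophilic and least flanked position, whereas C6 lies between two methoxy groups and C3 and the conjugated anisyl ring are far less activated.

Step 2
Reactants: 2 8-iodo-5,7-dimethoxy-2-(4-methoxyphenyl)chromen-4-one; 3 (2-bromo-5-methoxyphenyl)boronic acid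
Product: 4 8-(2-bromo-5-methoxyphenyl)-5,7-dimethoxy-2-(4-methoxyphenyl)chromen-4-one
Conditions: 3 (1.5 equiv), Pd(PPh3)4 (5 mol %), K2CO3, DMF/H2O (9:1), 90 °C
Reagents that add atoms: none
Why: Suzuki–Miyaura coupling in which zerovalent palladium with the modest ligand PPh3 should insert into the C8–I bond much faster than into the electron-rich C–Br bond (para to OMe) of 3 or 4, so the bromine survives as the handle for step 4.

Step 3
Reactants: 5 5,7-dihydroxychromen-4-one
Product: 6 5,7-di(propan-2-yloxy)chromen-4-one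
Conditions: 2-iodopropane (5 equiv), K2CO3 (5 equiv), DMF, 65 °C
Reagents that add atoms: 2-iodopropane, CC(C)I
Why: Williamson ether synthesis, in which excess secondary iodide and heat should also alkylate the hydrogen-bonded 5-OH while anhydrous carbonate spares the base-sensitive C2 of the pyranone.

Step 4
Reactants: 6 5,7-di(propan-2-yloxy)chromen-4-one; 4 8-(2-bromo-5-methoxyphenyl)-5,7-dimethoxy-2-(4-methoxyphenyl)chromen-4-one
Product: 8 protected biflavone 8-{5-methoxy-2-[4-oxo-5,7-di(propan-2-yloxy)chromen-2-yl]phenyl}-5,7-dimethoxy-2-(4-methoxyphenyl)chromen-4-one, via chromen-2-ylzinc chloride 7 (not isolated)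
Conditions: 6 (1.5 equiv), TMPZnCl·LiCl (1.4 equiv, TMP = 2,2,6,6-tetramethylpiperidin-1-yl), THF, 25 °C; then 4 (1.0 equiv), Pd(OAc)2 (5 mol %), SPhos (10 mol %), THF, 55 °C
Reagents that add atoms: none
Why: TMPZnCl·LiCl removes C2–H of 6, the most acidic C–H of ring C because its carbon carries O1 and is vinylogous to C4=O, and gives 7; zerovalent palladium formed from Pd(OAc)2 and SPhos then inserts into the C1'–Br bond of 4, 7 hands its chromenyl group to the divalent arylpalladium bromide and reductive elimination forms the C1'–C2 bond. The closest known reaction type is the regioselective zincation of chromones with TMP zinc amides followed by Negishi cross-coupling with aryl halides to give flavones. No ring is closed and no stereocentre is set, and the hindered C8–C2' axis stays uncontrolled. The step needs C2 over C3 zincation, which is secured by leaving out magnesium salts and other Lewis acids that bind C4=O and steer the base to C3, while the bulky isopropyl ethers shield C6–H and C8–H of ring A. It also needs 4 to stay unmetalated, which is secured by using less base than 6 so that no zinc amide is left when 4 is added, and the organozinc does not add to the flavone carbonyl of unit 1. The crowding beside C1' is met by a slim nucleophile flanked only by O1 and C3–H and by the bulky, electron-rich ligand SPhos, which speeds oxidative addition and reductive elimination.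

Step 5
Reactants: 8 protected biflavone 8-{5-methoxy-2-[4-oxo-5,7-di(propan-2-yloxy)chromen-2-yl]phenyl}-5,7-dimethoxy-2-(4-methoxyphenyl)chromen-4-one
Product: 9 8-[2-(5,7-dihydroxy-4-oxochromen-2-yl)-5-methoxyphenyl]-5-hydroxy-7-methoxy-2-(4-methoxyphenyl)chromen-4-one (target CNP0114008.0)
Conditions: BCl3 (1 M in CH2Cl2, 10 equiv), CH2Cl2, −78 °C to rt; then H2O/THF, rt
Reagents that add atoms: none
Why: Lewis acid ether cleavage, in which BCl3 should dealkylate both secondary isopropyl aryl ethers and, through a six-membered boron chelate with C4=O, the peri 5-OMe of unit 1, while the three non-chelated methyl ethers (7-OMe and both 4'-OMe groups) are inert to BCl3 at this temperature.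

Compound list
1 | 5,7-dimethoxy-2-(4-methoxyphenyl)chromen-4-one (apigenin trimethyl ether) | COc1ccc(-c2cc(=O)c3c(OC)cc(OC)cc3o2)cc1 | starting material
2 | 8-iodo-5,7-dimethoxy-2-(4-methoxyphenyl)chromen-4-one | COc1ccc(-c2cc(=O)c3c(OC)cc(OC)c(I)c3o2)cc1 | intermediate
3 | (2-bromo-5-methoxyphenyl)boronic acid | COc1ccc(Br)c(B(O)O)c1 | starting material
4 | 8-(2-bromo-5-methoxyphenyl)-5,7-dimethoxy-2-(4-methoxyphenyl)chromen-4-one | COc1ccc(-c2cc(=O)c3c(OC)cc(OC)c(-c4cc(OC)ccc4Br)c3o2)cc1 | intermediate
5 | 5,7-dihydroxychromen-4-one | Oc1cc(O)c2c(=O)ccoc2c1 | starting material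
6 | 5,7-di(propan-2-yloxy)chromen-4-one | CC(C)Oc1cc(OC(C)C)c2c(=O)ccoc2c1 | intermediate
7 | [4-oxo-5,7-di(propan-2-yloxy)chromen-2-yl]zinc chloride (LiCl complex, not isolated) | CC(C)Oc1cc(OC(C)C)c2c(=O)cc([Zn]Cl)oc2c1 | intermediate
8 | 8-{5-methoxy-2-[4-oxo-5,7-di(propan-2-yloxy)chromen-2-yl]phenyl}-5,7-dimethoxy-2-(4-methoxyphenyl)chromen-4-one | COc1ccc(-c2cc(=O)c3c(OC)cc(OC)c(-c4cc(OC)ccc4-c4cc(=O)c5c(OC(C)C)cc(OC(C)C)cc5o4)c3o2)cc1 | intermediate
9 | 8-[2-(5,7-dihydroxy-4-oxochromen-2-yl)-5-methoxyphenyl]-5-hydroxy-7-methoxy-2-(4-methoxyphenyl)chromen-4-one | COc1ccc(-c2cc(=O)c3c(O)cc(OC)c(-c4cc(OC)ccc4-c4cc(=O)c5c(O)cc(O)cc5o4)c3o2)cc1 | target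

Total step count: 5. Longest linear sequence: 4 steps (1 → 2 → 4 → 8 → 9).

Steps most likely to fail

**Step 4.** Transfer of the electron-poor chromenyl group from zinc to the crowded arylpalladium bromide may lag behind protonation or homocoupling of the organozinc. Metal coordination between C4=O and the 5-alkoxy oxygen may also divert part of the zincation to C3. The fallback sets out from 4 and 7 and comes back at 8, with the roles of the two partners exchanged.
- Miyaura borylation of 4 (B2pin2, KOAc, PdCl2(dppf), dioxane, 90 °C) should give the pinacol boronate 5,7-dimethoxy-8-[5-methoxy-2-(4,4,5,5-tetramethyl-1,3,2-dioxaborolan-2-yl)phenyl]-2-(4-methoxyphenyl)chromen-4-one F1.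
- Quenching 7 with I2 in THF should give 2-iodo-5,7-di(propan-2-yloxy)chromen-4-one F2. This compound is isolated, freed from any C3 isomer and checked before the union.
- Suzuki–Miyaura coupling of F1 with F2 (Pd(OAc)2, SPhos, K3PO4, toluene/H2O, 80 °C) then forms the same C1'–C2 bond. Oxidative addition now takes place at the unhindered vinylogous acyl iodide.

**Step 2.** Slow oxidative addition at the doubly ortho-oxygenated C8–I bond may let protodeboronation of 3 and insertion into C–Br bonds (oligomerization) compete. The fallback sets out from 2 and comes back at 4.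
- Miyaura borylation of 2 (B2pin2, KOAc, PdCl2(dppf), DMSO, 80 °C) should give 5,7-dimethoxy-2-(4-methoxyphenyl)-8-(4,4,5,5-tetramethyl-1,3,2-dioxaborolan-2-yl)chromen-4-one F3.
- F3 is coupled with commercial 1-bromo-2-iodo-4-methoxybenzene (Pd(PPh3)4, K2CO3, DME/H2O, 80 °C).
- The electrophile now carries an unhindered C–I bond beside its C–Br bond, so halogen discrimination no longer depends on a sluggish iodide.

**Step 5.** Cleavage of the non-chelated 7-O-isopropyl ether may stay incomplete, boron chelates may precipitate, and forcing the reaction may cost a non-chelated methyl ether. The fallback sets out from 5 and comes back at 9, and it replaces the single Lewis acid unmasking by two orthogonal ones.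
- Compound 5 is benzylated (BnBr, K2CO3, DMF, 80 °C) to give 5,7-bis(benzyloxy)chromen-4-one F4.
- F4 is zincated as in step 4 to give [5,7-bis(benzyloxy)-4-oxochromen-2-yl]zinc chloride F5.
- F5 is coupled in the same flask with 4 to give the dibenzyl biflavone 8-{2-[5,7-bis(benzyloxy)-4-oxochromen-2-yl]-5-methoxyphenyl}-5,7-dimethoxy-2-(4-methoxyphenyl)chromen-4-one F6.
- Hydrogenolysis (H2, Pd/C, EtOAc/MeOH, rt) should leave all methyl ethers untouched and give 8-[2-(5,7-dihydroxy-4-oxochromen-2-yl)-5-methoxyphenyl]-5,7-dimethoxy-2-(4-methoxyphenyl)chromen-4-one F7.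
- A single chelation-assisted demethylation of the peri 5-OMe (BCl3, CH2Cl2, −20 °C, then H2O) then gives 9.

Further compounds
F1 | step 4 | 5,7-dimethoxy-8-[5-methoxy-2-(4,4,5,5-tetramethyl-1,3,2-dioxaborolan-2-yl)phenyl]-2-(4-methoxyphenyl)chromen-4-one | COc1ccc(-c2cc(=O)c3c(OC)cc(OC)c(-c4cc(OC)ccc4B5OC(C)(C)C(C)(C)O5)c3o2)cc1
F2 | step 4 | 2-iodo-5,7-di(propan-2-yloxy)chromen-4-one | CC(C)Oc1cc(OC(C)C)c2c(=O)cc(I)oc2c1
F3 | step 2 | 5,7-dimethoxy-2-(4-methoxyphenyl)-8-(4,4,5,5-tetramethyl-1,3,2-dioxaborolan-2-yl)chromen-4-one | COc1ccc(-c2cc(=O)c3c(OC)cc(OC)c(B4OC(C)(C)C(C)(C)O4)c3o2)cc1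
F4 | step 5 | 5,7-bis(benzyloxy)chromen-4-one | O=c1ccoc2cc(OCc3ccccc3)cc(OCc3ccccc3)c12
F5 | step 5 | [5,7-bis(benzyloxy)-4-oxochromen-2-yl]zinc chloride | O=c1cc([Zn]Cl)oc2cc(OCc3ccccc3)cc(OCc3ccccc3)c12
F6 | step 5 | 8-{2-[5,7-bis(benzyloxy)-4-oxochromen-2-yl]-5-methoxyphenyl}-5,7-dimethoxy-2-(4-methoxyphenyl)chromen-4-one | COc1ccc(-c2cc(=O)c3c(OC)cc(OC)c(-c4cc(OC)ccc4-c4cc(=O)c5c(OCc6ccccc6)cc(OCc6ccccc6)cc5o4)c3o2)cc1
F7 | step 5 | 8-[2-(5,7-dihydroxy-4-oxochromen-2-yl)-5-methoxyphenyl]-5,7-dimethoxy-2-(4-methoxyphenyl)chromen-4-one | COc1ccc(-c2cc(=O)c3c(OC)cc(OC)c(-c4cc(OC)ccc4-c4cc(=O)c5c(O)cc(O)cc5o4)c3o2)cc1
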